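**Plan**

Rings: A is the 1,2,4-trisubstituted ring whose ether O goes to the meta-phenylene B; C is the para-phenylene; D is the 1,2,4-trisubstituted ring whose ether O goes to C.
Retrosynthesis: cut the two O–CH3 bonds (protecting groups), then the ring-D aryl C–CH2 bond of the A–CH2CH2–D bridge (opens the 20-membered ring to a 2-arylethanol), then the hydroxyethyl chain back to CHO, the B–O–A ether (SNAr), the B–CH2CH2–C bibenzyl (Wittig/hydrogenation) and the C–O–D ether (SNAr).
Forward: D–O–C ether, then bibenzyl C–B, then B–O–A ether, then CHO to CH2CH2OH, then macrocyclisation, then demethylation; the macrocycle is the only ring formed, in the last step but one.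
Enabling feature: the CH2 to be bonded is β to ring A, whose ether oxygen is para to the ethano chain, so ring A can bridge to a phenonium ion with two equivalent CH2 carbons; the ring-D carbon is para to the oxygen that ends as the free OH, the most nucleophilic C–H of the open chain. The ring therefore closes by C–H alkylation with no halide or metal on either partner.
Stereochemistry (assumption): the SMILES holds no stereocentre and no configured double bond, and the 20-membered ring is taken as conformationally mobile, so the target is achiral and no step sets configuration.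

Key step: step 8

**Route**

Step 1
Reactants: 1 guaiacol (2-methoxyphenol); 2 4-fluorobenzaldehyde
Product: 3 4-(2-methoxyphenoxy)benzaldehyde
Conditions: K2CO3, DMF, 120 °C
Reagents that add atoms: none
Why: SNAr (addition–elimination) of the guaiacolate on the fluoride para to the formyl group, which stabilises the Meisenheimer intermediate.

Step 2
Reactants: 4 3-(benzyloxy)benzyl bromide
Product: 5 [3-(benzyloxy)benzyl]triphenylphosphonium bromide
Conditions: PPh3, toluene, reflux
Reagents that add atoms: triphenylphosphine, c1ccc(cc1)P(c1ccccc1)c1ccccc1
Why: SN2 quaternisation of triphenylphosphine by a benzylic bromide, the standard preparation of a Wittig salt.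

Step 3
Reactants: 3 4-(2-methoxyphenoxy)benzaldehyde; 5 [3-(benzyloxy)benzyl]triphenylphosphonium bromide
Product: 7 1-(benzyloxy)-3-{2-[4-(2-methoxyphenoxy)phenyl]ethenyl}benzene (E/Z mixture), via benzylidene phosphorane 6 (not isolated)
Conditions: KOtBu, THF, 0 °C to rt
Reagents that add atoms: none
Why: Wittig olefination of a non-enolisable aryl aldehyde with a semi-stabilised benzylic ylide; the E/Z ratio does not matter because the alkene is saturated in step 4.

Step 4
Reactants: 7 1-(benzyloxy)-3-{2-[4-(2-methoxyphenoxy)phenyl]ethenyl}benzene
Product: 8 3-{2-[4-(2-methoxyphenoxy)phenyl]ethyl}phenol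
Conditions: H2 (1 atm), 10% Pd/C, EtOAc/MeOH, rt
Reagents that add atoms: none
Why: Catalytic hydrogenation should saturate the stilbene and hydrogenolyse the benzyl ether in one operation, while diaryl and methyl aryl ethers are inert, so only the ring-B phenol is unmasked.

Step 5
Reactants: 8 3-{2-[4-(2-methoxyphenoxy)phenyl]ethyl}phenol; 9 4-fluoro-3-methoxybenzaldehyde
Product: 10 3-methoxy-4-(3-{2-[4-(2-methoxyphenoxy)phenyl]ethyl}phenoxy)benzaldehyde
Conditions: Cs2CO3, DMSO, 120 °C
Reagents that add atoms: none
Why: SNAr of the caesium phenoxide of 8 on the fluoride para to the formyl group installs ring A with OMe ortho and the future chain carbon para to the new ether oxygen.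

Step 6
Reactants: 10 3-methoxy-4-(3-{2-[4-(2-methoxyphenoxy)phenyl]ethyl}phenoxy)benzaldehyde
Product: 11 4-ethenyl-2-methoxy-1-(3-{2-[4-(2-methoxyphenoxy)phenyl]ethyl}phenoxy)benzene
Conditions: Ph3PCH3Br, KOtBu, THF, 0 °C to rt
Reagents that add atoms: methyltriphenylphosphonium bromide, C[P+](c1ccccc1)(c1ccccc1)c1ccccc1.[Br-]
Why: Wittig methylenation of an aryl aldehyde with the unstabilised ylide should give the styrene cleanly.

Step 7
Reactants: 11 4-ethenyl-2-methoxy-1-(3-{2-[4-(2-methoxyphenoxy)phenyl]ethyl}phenoxy)benzene
Product: 13 2-[3-methoxy-4-(3-{2-[4-(2-methoxyphenoxy)phenyl]ethyl}phenoxy)phenyl]ethanol, via B-alkyl-9-BBN adduct 12 (not isolated)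
Conditions: 9-BBN, THF, 0 °C to rt; then 3 M NaOH, 30% H2O2, 0 °C to rt
Reagents that add atoms: hydrogen peroxide, OO (gives the hydroxyl oxygen of 13); 9-borabicyclo[3.3.1]nonane, B1C2CCCC1CCC2 (its boron and carbons are held only in 12)
Why: Brown hydroboration–oxidation; the bulky 9-BBN adds anti-Markovnikov to the styrene and alkaline peroxide replaces boron by OH to give the primary 2-arylethanol.

Step 8
Reactants: 13 2-[3-methoxy-4-(3-{2-[4-(2-methoxyphenoxy)phenyl]ethyl}phenoxy)phenyl]ethanol
Product: 15 di-O-methyl ether of the target (the 20-membered macrocycle with both phenols as OCH3), via ring-A phenonium cation 14 (not isolated)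
Conditions: TfOH (20 mol %), HFIP, 80 °C (sealed vessel), 13 added by syringe pump over 12 h, final concentration ca. 2 mM
Reagents that add atoms: none
Why: Proposed new method: TfOH in HFIP protonates the primary hydroxyl of 13, and ring A, whose diaryl-ether oxygen lies para to the ethanol chain, displaces water with anchimeric assistance to give the spiro[2.5]octadienyl (phenonium) cation 14, which the ring-D carbon para to the methoxy group opens at a cyclopropane CH2 in an SN2-like Friedel–Crafts event before losing a proton. The closest known reaction type is the acid-catalysed dehydrative Friedel–Crafts arylation of 2-arylethanols through phenonium ions in HFIP, known between separate molecules; its use for a macrocyclic closure is the untested element. One ring is closed, the 20-membered macrocycle, by intramolecular electrophilic aromatic substitution in which the arene attacks the three-membered ring from outside, and because both cyclopropane carbons are equivalent either opening gives the same ArCH2CH2Ar bridge. No stereocentre is formed. The step needs site selectivity and cyclisation over oligomerisation: ring D is the only nucleophilic ring with two oxygen donors and its C–H para to OMe is the most activated unhindered position, rings B and C carry one ether oxygen each and are reachable only through strained 9- to 15-membered cyclophane transition states, and slow addition keeps the concentration of 13 low. The bridged phenonium structure, not an open primary cation, should suppress hydride shift to the branched benzylic cation, and the poorly nucleophilic, ionising HFIP should sustain the cation until the arene reaches it.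

Step 9
Reactants: 15 di-O-methyl ether of the target
Product: 16 target CNP0329842.0 (macrocyclic bis(bibenzyl) diphenol)
Conditions: BBr3, CH2Cl2, −78 °C to rt; then H2O
Reagents that add atoms: none
Why: Lewis-acid ether cleavage; BBr3 coordinates each methoxy oxygen and bromide removes the methyl group by SN2, while the diaryl ether C(sp2)–O bonds should stay intact.

**Compound list**

1 | guaiacol (2-methoxyphenol) | COc1ccccc1O | starting material
2 | 4-fluorobenzaldehyde | O=Cc1ccc(F)cc1 | starting material
3 | 4-(2-methoxyphenoxy)benzaldehyde | COc1ccccc1Oc1ccc(C=O)cc1 | intermediate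
4 | 3-(benzyloxy)benzyl bromide | BrCc1cccc(OCc2ccccc2)c1 | starting material
5 | [3-(benzyloxy)benzyl]triphenylphosphonium bromide | [Br-].c1ccc(COc2cccc(C[P+](c3ccccc3)(c3ccccc3)c3ccccc3)c2)cc1 | intermediate
6 | [3-(benzyloxy)benzylidene]triphenylphosphorane (not isolated) | c1ccc(COc2cccc(C=P(c3ccccc3)(c3ccccc3)c3ccccc3)c2)cc1 | intermediate
7 | 1-(benzyloxy)-3-{2-[4-(2-methoxyphenoxy)phenyl]ethenyl}benzene, E/Z mixture | COc1ccccc1Oc1ccc(C=Cc2cccc(OCc3ccccc3)c2)cc1 | intermediate
8 | 3-{2-[4-(2-methoxyphenoxy)phenyl]ethyl}phenol | COc1ccccc1Oc1ccc(CCc2cccc(O)c2)cc1 | intermediate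
9 | 4-fluoro-3-methoxybenzaldehyde | COc1cc(C=O)ccc1F | starting material
10 | 3-methoxy-4-(3-{2-[4-(2-methoxyphenoxy)phenyl]ethyl}phenoxy)benzaldehyde | COc1ccccc1Oc1ccc(CCc2cccc(Oc3ccc(C=O)cc3OC)c2)cc1 | intermediate
11 | 4-ethenyl-2-methoxy-1-(3-{2-[4-(2-methoxyphenoxy)phenyl]ethyl}phenoxy)benzene | COc1ccccc1Oc1ccc(CCc2cccc(Oc3ccc(C=C)cc3OC)c2)cc1 | intermediate
12 | 9-{2-[3-methoxy-4-(3-{2-[4-(2-methoxyphenoxy)phenyl]ethyl}phenoxy)phenyl]ethyl}-9-borabicyclo[3.3.1]nonane (not isolated) | COc1ccccc1Oc1ccc(CCc2cccc(Oc3ccc(CCB4C5CCCC4CCC5)cc3OC)c2)cc1 | intermediate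
13 | 2-[3-methoxy-4-(3-{2-[4-(2-methoxyphenoxy)phenyl]ethyl}phenoxy)phenyl]ethanol | COc1ccccc1Oc1ccc(CCc2cccc(Oc3ccc(CCO)cc3OC)c2)cc1 | intermediate
14 | ring-A phenonium (spiro[2.5]octadienyl) cation, triflate counter-ion, oxocarbenium resonance form drawn (not isolated) | COC1=CC2(CC2)C=CC1=[O+]c1cccc(CCc2ccc(Oc3ccccc3OC)cc2)c1 | intermediate
15 | di-O-methyl ether of the target macrocycle | COc1cc2ccc1Oc1cccc(c1)CCc1ccc(cc1)Oc1cc(ccc1OC)CC2 | intermediate
16 | target CNP0329842.0 | Oc1cc2ccc1Oc1cccc(c1)CCc1ccc(cc1)Oc1cc(ccc1O)CC2 | target

**Summary**

Total step count: 9. Longest linear sequence: 8 steps (steps 1 and 3–9; the branch through step 2 is equally long).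

Steps most likely to fail:

1. Step 8 (Proposed new method). Capture of the phenonium ion by solvent, by a second molecule (oligomerisation) or by another ring position (para to the aryloxy oxygen of ring D, or ortho to the ether oxygen of ring C) may outrun the 20-membered closure. Hydride shift to the benzylic cation may also give branched 1,1-diarylethane linkages. The fallback uses known chemistry, sets out from 13 and returns at 15. Alcohol 13 would be oxidised (cat. TEMPO, PhI(OAc)2, MeCN/H2O) to [3-methoxy-4-(3-{2-[4-(2-methoxyphenoxy)phenyl]ethyl}phenoxy)phenyl]acetic acid F1, which would be converted with oxalyl chloride and cat. DMF in CH2Cl2 into the arylacetyl chloride F2. Slow addition of F2 to SnCl4 in CH2Cl2 at 0 °C under high dilution should close the ring by Friedel–Crafts acylation at the same ring-D carbon (para to OMe) to give the macrocyclic deoxybenzoin F3. Ionic hydrogenation of this para-alkoxyaryl ketone (Et3SiH, TFA, rt) should then give 15.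

2. Step 5. The fluoride of 9 is deactivated by the ortho methoxy group, so the addition–elimination may be sluggish and base-mediated degradation of the aldehyde may compete at the temperature required. The fallback replaces SNAr by a copper-catalysed Ullmann-type ether coupling of 8 with 4-bromo-3-methoxybenzaldehyde (COc1cc(C=O)ccc1Br; CuI, N,N-dimethylglycine, Cs2CO3, dioxane, 100 °C). It sets out from 8 and returns at 10, with no new intermediate.

3. Step 9. Cleavage of the two methoxy groups, each flanked by an aryloxy group, may be incomplete, or the strong Lewis acid may cause ring bromination or scission of a diaryl ether on the electron-rich macrocycle. The fallback is nucleophilic demethylation by SN2 attack of sodium ethanethiolate at the methyl carbons (NaSEt, DMF, 130 °C, then acidic work-up), which cannot touch aryl–O–aryl bonds. It sets out from 15 and ends at 16, with no new intermediate.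

**Further compounds**

F1 | step 8 | [3-methoxy-4-(3-{2-[4-(2-methoxyphenoxy)phenyl]ethyl}phenoxy)phenyl]acetic acid | COc1ccccc1Oc1ccc(CCc2cccc(Oc3ccc(CC(=O)O)cc3OC)c2)cc1
F2 | step 8 | [3-methoxy-4-(3-{2-[4-(2-methoxyphenoxy)phenyl]ethyl}phenoxy)phenyl]acetyl chloride | COc1ccccc1Oc1ccc(CCc2cccc(Oc3ccc(CC(=O)Cl)cc3OC)c2)cc1
F3 | step 8 | macrocyclic deoxybenzoin (15 with C=O at the CH2 on ring D) | COc1cc2ccc1Oc1cccc(c1)CCc1ccc(cc1)Oc1cc(ccc1OC)C(=O)C2
F0 | step 5 | none | none
F0 | step 9 | none | none
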